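The cyclohexane (C1 = CCl(CH3), C2 = CH2, C3 = quaternary carbon with CH3 and the bromovinyl arm, C4 = CHBr, C5 = CH2, C6 = CHCl) hides a β-hydroxy ketone: the heteroatoms on C4 and C6 are 1,3-related across C5, and the one-carbon arm on C3 is the survivor of two identical formyl groups. A single enamine aldol of an achiral methyl ketone, tethered to a methyl-bearing carbon that carries two enantiotopic CHO groups, forms C4–C5, closes the six-membered ring and sets C3 and C4. The C4 hydroxyl then steers an epoxidation of C1=C6, and three invertive substitutions place bromine and both chlorines.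

Key step: step 4

Assumption: the sense of induction is carried over from the Hajos–Parrish cyclisation, in which (S)-proline gives the (S)-configured quaternary carbon and the priority order at that carbon is the same as here, so (R)-proline is assigned to the (1R,2R) ketol; if the sense proves opposite, only the catalyst enantiomer changes. Ring atoms are called C1–C6 as in the target in all Why lines.

Step 1
Reactants: 1 diethyl methylmalonate; 2 methyl vinyl ketone
Product: 3 diethyl 2-methyl-2-(3-oxobutyl)propanedioate
Conditions: NaOEt (5 mol %), EtOH, 0 → 20 °C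
Reagents that add atoms: none
Why: Base-catalysed Michael addition of the malonate anion to the unhindered enone, in which the new quaternary carbon is not yet stereogenic because its two ester arms are identical.

Step 2
Reactants: 3 diethyl 2-methyl-2-(3-oxobutyl)propanedioate
Product: 4 2-(hydroxymethyl)-2-methylhexane-1,5-diol (racemic at the secondary carbinol)
Conditions: LiAlH4, THF, 0 °C → reflux; water/NaOH work-up
Reagents that add atoms: none
Why: Exhaustive hydride reduction (LiAlH4) of both esters and the ketone gives the triol directly, so no ketal has to be put on and taken off, and the racemic secondary carbinol is erased by the next step.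

Step 3
Reactants: 4 2-(hydroxymethyl)-2-methylhexane-1,5-diol
Product: 5 2-methyl-2-(3-oxobutyl)propanedial
Conditions: (COCl)2, DMSO, CH2Cl2, −78 °C; Et3N, −78 → 0 °C; used crude at once
Reagents that add atoms: none
Why: Triple Swern oxidation, in which all three hydroxyls are converted to alkoxysulfonium ions before Et3N is added, so that no hydroxy aldehyde is left to lactolise and the non-enolisable 2,2-disubstituted dialdehyde meets only cold, anhydrous amine base.

Step 4
Reactants: 5 2-methyl-2-(3-oxobutyl)propanedial
Product: 6 (1R,2R)-2-hydroxy-1-methyl-4-oxocyclohexane-1-carbaldehyde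
Conditions: (R)-proline (20 mol %), DMF, 4 → 20 °C
Reagents that add atoms: none
Why: Enamine catalysis: (R)-proline condenses with the methyl ketone, the only enolisable carbonyl, and the terminal enamine carbon (C5) adds to one formyl carbon (C4) while the carboxylic acid hydrogen-bonds to that formyl oxygen, which is the Hajos–Parrish type of intramolecular proline aldol transferred to a pair of acyclic formyl groups. The ring closes in a 6-(enolendo)-exo-trig mode, the only productive one, since attack through the internal α-carbon (C1) would give a cyclobutane and C3 carries no α-hydrogen. C3 is set by the catalyst's choice between the two enantiotopic formyl groups, made within a chair in which the reacting C=O is pseudo-axial so that it reaches the acid. C4 is set by the same chair, the carbonyl face attacked being the one turned toward the carboxylic acid. The selectivity needed is hydroxyl trans to the surviving formyl group; it should follow because the C3 methyl prefers the equatorial site and the spectator formyl the axial one, anti to the reacting carbonyl dipole, as in the Hajos–Parrish ketol, where the new hydroxyl is cis to the angular methyl. The neutral conditions should leave the ketol undehydrated, and it is silylated at once to block retro-aldol.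

Step 5
Reactants: 6 (1R,2R)-2-hydroxy-1-methyl-4-oxocyclohexane-1-carbaldehyde
Product: 7 (1R,2R)-2-[(tert-butyldimethylsilyl)oxy]-1-methyl-4-oxocyclohexane-1-carbaldehyde
Conditions: TBSOTf, 2,6-lutidine, CH2Cl2, −78 °C
Reagents that add atoms: tert-butyldimethylsilyl trifluoromethanesulfonate, CC(C)(C)[Si](C)(C)OS(=O)(=O)C(F)(F)F
Why: Silyl ether formation with the silyl triflate and a hindered pyridine base, fast enough at −78 °C for the neopentyl-type alcohol while ketone and aldehyde are left alone, blocks retro-aldol and E1cB loss of the C4 oxygen in the enolate step ahead and touches no stereocentre.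

Step 6
Reactants: 7 (1R,2R)-2-[(tert-butyldimethylsilyl)oxy]-1-methyl-4-oxocyclohexane-1-carbaldehyde
Product: 8 (3R,4S)-4-[(E)-2-bromoethenyl]-3-[(tert-butyldimethylsilyl)oxy]-4-methylcyclohexan-1-one
Conditions: CrBr2, CHBr3, THF, 0 → 50 °C
Reagents that add atoms: bromoform, BrC(Br)Br
Why: Takai olefination, in which the geminal dichromium species formed from bromoform and divalent chromium adds to the aldehyde and eliminates to the (E)-bromoalkene, is selective for aldehydes over ketones, and the use of CrBr2 in place of CrCl2 avoids halide scrambling in the vinyl halide.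

Step 7
Reactants: 8 (3R,4S)-4-[(E)-2-bromoethenyl]-3-[(tert-butyldimethylsilyl)oxy]-4-methylcyclohexan-1-one
Product: 11 (4S,5R)-4-[(E)-2-bromoethenyl]-5-[(tert-butyldimethylsilyl)oxy]-4-methyl-2-methylidenecyclohexan-1-one, via Mannich base 9 (not isolated), via trimethylammonium iodide 10 (not isolated)
Conditions: LiN(iPr)2, THF, −78 °C; Me2N=CH2+ I−, −78 → 0 °C; then MeI, CH2Cl2, 20 °C; then aq NaHCO3, CH2Cl2, 20 °C; product used without delay
Reagents that add atoms: N,N-dimethylmethyleneiminium iodide, C=[N+](C)C.[I-]
Why: Enolate Mannich reaction followed by quaternisation and base-induced elimination (Eschenmoser methylenation): kinetic deprotonation should take place at C1, the α-carbon remote from the silyloxy-bearing C4 and the less shielded one, and the exocyclic methylene it ends with is the future C1 methyl carbon, the transient C1 stereocentre being lost again.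

Step 8
Reactants: 11 (4S,5R)-4-[(E)-2-bromoethenyl]-5-[(tert-butyldimethylsilyl)oxy]-4-methyl-2-methylidenecyclohexan-1-one
Product: 12 (4S,5R)-4-[(E)-2-bromoethenyl]-5-[(tert-butyldimethylsilyl)oxy]-4-methyl-2-methylidenecyclohexan-1-ol (both epimers at the new carbinol)
Conditions: NaBH4, CeCl3·7H2O, MeOH, −78 °C
Reagents that add atoms: none
Why: Luche reduction, in which CeCl3 makes borohydride add 1,2 to the α-methylene ketone without conjugate reduction, gives the allylic alcohol as a mixture of C6 epimers, both of which serve because C6 becomes trigonal in the next step.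

Step 9
Reactants: 12 (4S,5R)-4-[(E)-2-bromoethenyl]-5-[(tert-butyldimethylsilyl)oxy]-4-methyl-2-methylidenecyclohexan-1-ol
Product: 15 tert-butyl{[(1R,6S)-6-[(E)-2-bromoethenyl]-4,6-dimethylcyclohex-3-en-1-yl]oxy}dimethylsilane, via sulfonyl hydrazone 13 (not isolated), via allylic diazene 14 (not isolated)
Conditions: IPNBSH (N-isopropylidene-N′-(2-nitrobenzenesulfonyl)hydrazine), PPh3, DEAD, THF, 0 → 23 °C; then CF3CH2OH–H2O (1:1), 23 °C
Reagents that add atoms: none
Why: Reductive 1,3-transposition of an allylic alcohol through a Mitsunobu-derived allylic diazene: hydrolysis of the hydrazone and loss of the sulfinate give the monoalkyl diazene, which passes its hydrogen to the methylene carbon in a retro-ene step with loss of N2, so the double bond moves to C1=C6 and the methylene becomes the C1 methyl group without palladium or acid that could harm the vinyl bromide or the silyl ether.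

Step 10
Reactants: 15 tert-butyl{[(1R,6S)-6-[(E)-2-bromoethenyl]-4,6-dimethylcyclohex-3-en-1-yl]oxy}dimethylsilane
Product: 16 (1R,6S)-6-[(E)-2-bromoethenyl]-4,6-dimethylcyclohex-3-en-1-ol
Conditions: Bu4NF, THF, 0 → 20 °C
Reagents that add atoms: none
Why: Fluoride-induced cleavage of the silyl ether frees the C4 hydroxyl for the directed epoxidation, and the (E)-bromoalkene, whose vinylic hydrogen is cis to bromine, should not eliminate under these conditions.

Step 11
Reactants: 16 (1R,6S)-6-[(E)-2-bromoethenyl]-4,6-dimethylcyclohex-3-en-1-ol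
Product: 17 (1S,3R,4S,6R)-4-[(E)-2-bromoethenyl]-4,6-dimethyl-7-oxabicyclo[4.1.0]heptan-3-ol (epoxide oxygen cis to the hydroxyl)
Conditions: VO(acac)2 (5 mol %), t-BuOOH, CH2Cl2, 0 → 20 °C
Reagents that add atoms: tert-butyl hydroperoxide, CC(C)(C)OO
Why: Hydroxyl-directed epoxidation of a cyclic homoallylic alcohol with VO(acac)2 and t-BuOOH: the vanadium alkoxide of the C4 hydroxyl delivers oxygen to the electron-rich trisubstituted C1=C6 bond on its own face, which sets C1 and C6 with the epoxide oxygen cis to the hydroxyl, while the electron-poor bromoalkene does not react.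

Step 12
Reactants: 17 (1S,3R,4S,6R)-4-[(E)-2-bromoethenyl]-4,6-dimethyl-7-oxabicyclo[4.1.0]heptan-3-ol
Product: 18 (1S,3R,4S,6R)-4-[(E)-2-bromoethenyl]-4,6-dimethyl-7-oxabicyclo[4.1.0]heptan-3-yl trifluoromethanesulfonate
Conditions: Tf2O, pyridine, CH2Cl2, −40 °C; cold aq NaHCO3 work-up, used crude
Reagents that add atoms: trifluoromethanesulfonic anhydride, O=S(=O)(OS(=O)(=O)C(F)(F)F)C(F)(F)F
Why: Sulfonylation with triflic anhydride and pyridine converts the C4 hydroxyl with retention into the best available leaving group, which is needed because C4 adjoins the quaternary C3, and the epoxide oxygen, lying on the same face as the triflate, cannot take part in its departure.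

Step 13
Reactants: 18 (1S,3R,4S,6R)-4-[(E)-2-bromoethenyl]-4,6-dimethyl-7-oxabicyclo[4.1.0]heptan-3-yl trifluoromethanesulfonate
Product: 19 (1R,3S,4S,6S)-4-bromo-3-[(E)-2-bromoethenyl]-1,3-dimethyl-7-oxabicyclo[4.1.0]heptane
Conditions: Bu4NBr, toluene, 0 → 40 °C
Reagents that add atoms: tetrabutylammonium bromide, CCCC[N+](CCCC)(CCCC)CCCC.[Br-]
Why: SN2 displacement of the triflate by bromide in a non-ionising solvent inverts C4 and so places bromine cis to the bromovinyl arm; it is run at the epoxide stage because the flattened ring can present the triflate equatorially, where the incoming bromide eclipses no substituent of C3, and because no ring alkene remains that could participate.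

Step 14
Reactants: 19 (1R,3S,4S,6S)-4-bromo-3-[(E)-2-bromoethenyl]-1,3-dimethyl-7-oxabicyclo[4.1.0]heptane
Product: 21 (1S,2S,4R,5S)-2-bromo-1-[(E)-2-bromoethenyl]-4,5-dichloro-1,5-dimethylcyclohexane, via chloro oxyphosphonium chloride 20 (not isolated)
Conditions: Ph3PCl2, toluene, 0 → 80 °C
Reagents that add atoms: dichlorotriphenylphosphorane, ClP(Cl)(c1ccccc1)(c1ccccc1)c1ccccc1
Why: Deoxydichlorination of an epoxide with dichlorotriphenylphosphorane, an Appel-type double inversion: after phosphonium activation of the epoxide oxygen, chloride opens the C1–O bond at the tertiary carbon from the opposite face (trans-diaxial opening), and a second chloride displaces Ph3PO from C6 with inversion, so both chlorines end cis to each other on the face opposite to the former epoxide oxygen, which sets C1 and C6 of the target.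

Compound list

1 | diethyl methylmalonate (diethyl 2-methylpropanedioate) | CCOC(=O)C(C)C(=O)OCC | starting material
2 | methyl vinyl ketone (but-3-en-2-one) | CC(=O)C=C | starting material
3 | diethyl 2-methyl-2-(3-oxobutyl)propanedioate | CCOC(=O)C(C)(CCC(C)=O)C(=O)OCC | intermediate
4 | 2-(hydroxymethyl)-2-methylhexane-1,5-diol (racemic) | CC(O)CCC(C)(CO)CO | intermediate
5 | 2-methyl-2-(3-oxobutyl)propanedial | CC(=O)CCC(C)(C=O)C=O | intermediate
6 | (1R,2R)-2-hydroxy-1-methyl-4-oxocyclohexane-1-carbaldehyde | O=C[C@]1(C)CCC(=O)C[C@H]1O | intermediate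
7 | (1R,2R)-2-[(tert-butyldimethylsilyl)oxy]-1-methyl-4-oxocyclohexane-1-carbaldehyde | O=C[C@]1(C)CCC(=O)C[C@H]1O[Si](C)(C)C(C)(C)C | intermediate
8 | (3R,4S)-4-[(E)-2-bromoethenyl]-3-[(tert-butyldimethylsilyl)oxy]-4-methylcyclohexan-1-one | O=C1C[C@@H](O[Si](C)(C)C(C)(C)C)[C@](C)(/C=C/Br)CC1 | intermediate
9 | Mannich base: (4S,5R)-4-[(E)-2-bromoethenyl]-5-[(tert-butyldimethylsilyl)oxy]-2-[(dimethylamino)methyl]-4-methylcyclohexan-1-one (both C2 epimers) | O=C1C[C@@H](O[Si](C)(C)C(C)(C)C)[C@](C)(/C=C/Br)CC1CN(C)C | intermediate
10 | trimethylammonium iodide obtained from 9 with MeI (N-methyl quaternary salt, both epimers) | O=C1C[C@@H](O[Si](C)(C)C(C)(C)C)[C@](C)(/C=C/Br)CC1C[N+](C)(C)C.[I-] | intermediate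
11 | (4S,5R)-4-[(E)-2-bromoethenyl]-5-[(tert-butyldimethylsilyl)oxy]-4-methyl-2-methylidenecyclohexan-1-one | O=C1C[C@@H](O[Si](C)(C)C(C)(C)C)[C@](C)(/C=C/Br)CC1=C | intermediate
12 | (4S,5R)-4-[(E)-2-bromoethenyl]-5-[(tert-butyldimethylsilyl)oxy]-4-methyl-2-methylidenecyclohexan-1-ol (both C1 epimers) | OC1C[C@@H](O[Si](C)(C)C(C)(C)C)[C@](C)(/C=C/Br)CC1=C | intermediate
13 | sulfonyl hydrazone: acetone N-allyl-N-(2-nitrobenzenesulfonyl)hydrazone in which the allyl group is the ring carbon of 12 that bore the hydroxyl | CC(C)=NN(C1C[C@@H](O[Si](C)(C)C(C)(C)C)[C@](C)(/C=C/Br)CC1=C)S(=O)(=O)c1ccccc1[N+](=O)[O-] | intermediate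
14 | allylic diazene: the HN=N– derivative at the same ring carbon | N=NC1C[C@@H](O[Si](C)(C)C(C)(C)C)[C@](C)(/C=C/Br)CC1=C | intermediate
15 | tert-butyl{[(1R,6S)-6-[(E)-2-bromoethenyl]-4,6-dimethylcyclohex-3-en-1-yl]oxy}dimethylsilane | CC1=CC[C@@H](O[Si](C)(C)C(C)(C)C)[C@](C)(/C=C/Br)C1 | intermediate
16 | (1R,6S)-6-[(E)-2-bromoethenyl]-4,6-dimethylcyclohex-3-en-1-ol | CC1=CC[C@@H](O)[C@](C)(/C=C/Br)C1 | intermediate
17 | (1S,3R,4S,6R)-4-[(E)-2-bromoethenyl]-4,6-dimethyl-7-oxabicyclo[4.1.0]heptan-3-ol | C[C@@]12C[C@@](C)(/C=C/Br)[C@H](O)C[C@@H]1O2 | intermediate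
18 | (1S,3R,4S,6R)-4-[(E)-2-bromoethenyl]-4,6-dimethyl-7-oxabicyclo[4.1.0]heptan-3-yl trifluoromethanesulfonate | C[C@@]12C[C@@](C)(/C=C/Br)[C@H](OS(=O)(=O)C(F)(F)F)C[C@@H]1O2 | intermediate
19 | (1R,3S,4S,6S)-4-bromo-3-[(E)-2-bromoethenyl]-1,3-dimethyl-7-oxabicyclo[4.1.0]heptane | C[C@@]12C[C@@](C)(/C=C/Br)[C@@H](Br)C[C@@H]1O2 | intermediate
20 | {[(1S,2S,4S,5S)-5-bromo-4-[(E)-2-bromoethenyl]-2-chloro-2,4-dimethylcyclohexyl]oxy}triphenylphosphonium chloride | C[C@]1(Cl)C[C@@](C)(/C=C/Br)[C@@H](Br)C[C@@H]1O[P+](c1ccccc1)(c1ccccc1)c1ccccc1.[Cl-] | intermediate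
21 | (1S,2S,4R,5S)-2-bromo-1-[(E)-2-bromoethenyl]-4,5-dichloro-1,5-dimethylcyclohexane | C[C@]1(Cl)C[C@@](C)(/C=C/Br)[C@@H](Br)C[C@H]1Cl | target

Total steps: 14. Longest linear sequence: 14 steps (from 1 and 2 to 21).

Steps most likely to fail

Step 4. What may go wrong: the catalyst may discriminate poorly between the two enantiotopic formyl groups or between the faces of the one attacked (low enantiomeric purity, or the cis ketol through the chair with axial methyl), and the ketol may dehydrate or revert by retro-aldol before it is silylated. Fallback, setting out from 3 and coming back at 7: the prochiral carbon is desymmetrised enzymatically one oxidation level lower, and the aldol then only closes the ring. Ketalisation of 3 (ethylene glycol, pTsOH, toluene, water removal) should give dioxolane diester F1, and LiAlH4 the prochiral dioxolane diol F2. Lipase-catalysed monoacetylation with vinyl acetate (enzyme chosen by screening; lipase hydrolysis of the diacetate reaches the antipodal series if needed) should give (R)-monoacetate F3. Dess–Martin oxidation leads to acetoxy aldehyde F4, and mild aqueous acid removes the ketal to give keto aldehyde F5. Its (R)-proline-mediated intramolecular aldol, now responsible only for the carbinol centre, gives ketol acetate F6. Silylation with TBSOTf gives silyl ether acetate F7, K2CO3 in MeOH the primary alcohol F8, and Dess–Martin oxidation returns 7.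

Step 13. What may go wrong: substitution at the neopentyl-type C4 may be outrun by E2 loss of triflate toward C5 or by opening of the trisubstituted epoxide by bromide. Fallback, setting out from 17 and coming back at 21: the bromination is postponed until no epoxide is left. Acetylation of 17 (Ac2O, pyridine, DMAP) gives epoxy acetate F9, and Ph3PCl2 as in step 14 converts the epoxide into the cis dichloride, giving dichloro acetate F10. Methanolysis (K2CO3, MeOH) frees dichloro alcohol F11, Tf2O and pyridine give dichloro triflate F12, and Bu4NBr in toluene gives 21 by inversion at C4. The substitution then takes place on a ring whose two chlorines disfavour ionisation and which holds nothing that bromide or acid can open.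

Step 14. What may go wrong: displacement of Ph3PO at C6, slowed by the fully substituted C1, may lose out to a 1,2-chlorine shift through a chloronium ion, which would scramble C1, or to elimination toward C5. Fallback, setting out from 19 and coming back at 21: the two C–Cl bonds are made in separate operations with an isolated intermediate. Anhydrous HCl in Et2O at −40 °C should open the epoxide at the tertiary carbon in the trans-diaxial sense to give chlorohydrin F13. Tf2O and pyridine then give chloro triflate F14, and Bu4NCl in toluene displaces the triflate with inversion to give 21. The much better leaving group lets this substitution run cold, where participation and elimination are slower.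

Further compounds

F1 | step 4 | diethyl 2-methyl-2-[2-(2-methyl-1,3-dioxolan-2-yl)ethyl]propanedioate | CCOC(=O)C(C)(CCC1(C)OCCO1)C(=O)OCC
F2 | step 4 | 2-methyl-2-[2-(2-methyl-1,3-dioxolan-2-yl)ethyl]propane-1,3-diol | CC1(CCC(C)(CO)CO)OCCO1
F3 | step 4 | (2R)-2-(hydroxymethyl)-2-methyl-4-(2-methyl-1,3-dioxolan-2-yl)butyl acetate | CC(=O)OC[C@@](C)(CO)CCC1(C)OCCO1
F4 | step 4 | (2S)-2-formyl-2-methyl-4-(2-methyl-1,3-dioxolan-2-yl)butyl acetate | CC(=O)OC[C@@](C)(C=O)CCC1(C)OCCO1
F5 | step 4 | (2S)-2-formyl-2-methyl-5-oxohexyl acetate | CC(=O)OC[C@@](C)(C=O)CCC(C)=O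
F6 | step 4 | [(1S,2R)-2-hydroxy-1-methyl-4-oxocyclohexyl]methyl acetate | O=C1CC[C@@](C)(COC(C)=O)[C@H](O)C1
F7 | step 4 | [(1S,2R)-2-[(tert-butyldimethylsilyl)oxy]-1-methyl-4-oxocyclohexyl]methyl acetate | O=C1CC[C@@](C)(COC(C)=O)[C@H](O[Si](C)(C)C(C)(C)C)C1
F8 | step 4 | (3R,4S)-3-[(tert-butyldimethylsilyl)oxy]-4-(hydroxymethyl)-4-methylcyclohexan-1-one | O=C1CC[C@@](C)(CO)[C@H](O[Si](C)(C)C(C)(C)C)C1
F9 | step 13 | (1S,3R,4S,6R)-4-[(E)-2-bromoethenyl]-4,6-dimethyl-7-oxabicyclo[4.1.0]heptan-3-yl acetate | C[C@@]12C[C@@](C)(/C=C/Br)[C@H](OC(C)=O)C[C@@H]1O2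
F10 | step 13 | (1R,2S,4S,5R)-2-[(E)-2-bromoethenyl]-4,5-dichloro-2,4-dimethylcyclohexyl acetate | C[C@]1(Cl)C[C@@](C)(/C=C/Br)[C@H](OC(C)=O)C[C@H]1Cl
F11 | step 13 | (1R,2S,4S,5R)-2-[(E)-2-bromoethenyl]-4,5-dichloro-2,4-dimethylcyclohexan-1-ol | C[C@]1(Cl)C[C@@](C)(/C=C/Br)[C@H](O)C[C@H]1Cl
F12 | step 13 | (1R,2S,4S,5R)-2-[(E)-2-bromoethenyl]-4,5-dichloro-2,4-dimethylcyclohexyl trifluoromethanesulfonate | C[C@]1(Cl)C[C@@](C)(/C=C/Br)[C@H](OS(=O)(=O)C(F)(F)F)C[C@H]1Cl
F13 | step 14 | (1S,2S,4S,5S)-5-bromo-4-[(E)-2-bromoethenyl]-2-chloro-2,4-dimethylcyclohexan-1-ol | C[C@]1(Cl)C[C@@](C)(/C=C/Br)[C@@H](Br)C[C@@H]1O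
F14 | step 14 | (1S,2S,4S,5S)-5-bromo-4-[(E)-2-bromoethenyl]-2-chloro-2,4-dimethylcyclohexyl trifluoromethanesulfonate | C[C@]1(Cl)C[C@@](C)(/C=C/Br)[C@@H](Br)C[C@@H]1OS(=O)(=O)C(F)(F)F
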